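**Plan**

- Locants: the flavanone unit is C2–C8a with ring B C1'–C6'. The flavone unit is C2''–C8a'', and its anisyl ring carries triple primes.
- Cuts: flavanone O1–C2 and C2–C3 (oxa-Michael, Knoevenagel); flavone O1''–C2'' and C4''–C4a'' (phenol addition to an arylpropiolate, Friedel–Crafts); flavone ring A across C8''–C8a'', C6''–C7'' and C4a''–C8a'', back to a ring B siloxyalkyne and 3-ethoxycyclobutenone.
- Enabling feature: C8'' bears ring B and lies between the oxygenated carbons C7'' and C8a'', with the C5'' oxygen para to it. An alkoxyvinylketene and an aryl siloxyalkyne assemble exactly this pattern, so the crowded C3'–C8'' bond is never made by aryl–aryl coupling.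
- Forward order: ring B ester, siloxyalkyne, benzannulation (flavone ring A), flavone pyranone ring, aldehyde release and ether adjustment, alkylidene β-ketoester with the phloroacetophenone piece, flavanone pyranone ring, hydrogenolysis.
- Stereochemistry: the only stereocentre, C2 (S), is set late by a cinchona-thiourea-catalysed oxa-Michael ring closure. Afterwards it meets only acid decarboxylation and neutral hydrogenolysis.

Key step: step 4

Remark: the C3'–C8'' axis has only O, O and H ortho substituents and is assumed to rotate freely at room temperature, so C2 is the only stereogenic element to control.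

Remark: the epi-quinidine-derived thiourea is assumed to give the (2S) ring closure; should the first assay show the opposite sense, its epi-quinine-derived pseudoenantiomer is used under the same conditions.

**Route**

Step 1
Reactants: 1 methyl 5-formyl-2-hydroxybenzoate
Product: 2 methyl 5-formyl-2-isopropoxybenzoate
Conditions: 2-bromopropane, K2CO3, KI (cat.), DMF, 60 °C
Reagents that add atoms: 2-bromopropane, CC(C)Br
Why: Williamson etherification of the acidic salicylate phenol; the isopropyl ether has no benzylic C–H to be lithiated in step 3, tolerates base and trifluoroacetic acid, and is cleaved by BCl3 in step 10.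

Step 2
Reactants: 2 methyl 5-formyl-2-isopropoxybenzoate
Product: 3 methyl 5-(1,3-dioxolan-2-yl)-2-isopropoxybenzoate
Conditions: ethylene glycol, p-TsOH·H2O (cat.), toluene, reflux, Dean–Stark
Reagents that add atoms: ethylene glycol, OCCO
Why: Acid-catalysed acetalisation with azeotropic removal of water masks the aldehyde against the lithium reagents of step 3, and the ester and aryl ether are unaffected.

Step 3
Reactants: 3 methyl 5-(1,3-dioxolan-2-yl)-2-isopropoxybenzoate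
Product: 5 {[5-(1,3-dioxolan-2-yl)-2-isopropoxyphenyl]ethynyl}oxy(triisopropyl)silane, via lithium ynolate 4 (not isolated)
Conditions: CH2Br2, lithium 2,2,6,6-tetramethylpiperidide, THF, −78 °C; then n-BuLi, −78 → 0 °C; then TIPSOTf, −78 °C → rt
Reagents that add atoms: dibromomethane, BrCBr; triisopropylsilyl trifluoromethanesulfonate, CC(C)[Si](OS(=O)(=O)C(F)(F)F)(C(C)C)C(C)C
Why: Kowalski ester homologation, in which LiCHBr2 adds to the ester and the dibromoketone enolate undergoes bromine–lithium exchange and 1,2-aryl shift to ynolate 4, which the bulky silyl triflate traps on oxygen; acetal and isopropyl ether are inert to the lithium reagents.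

Step 4
Reactants: 5 {[5-(1,3-dioxolan-2-yl)-2-isopropoxyphenyl]ethynyl}oxy(triisopropyl)silane; 6 3-ethoxycyclobut-2-en-1-one
Product: 11 2-[5-(1,3-dioxolan-2-yl)-2-isopropoxyphenyl]-5-ethoxy-3-[(triisopropylsilyl)oxy]phenol, via vinylketene 7 (not isolated), via vinylcyclobutenone 8 (not isolated), via dienylketene 9 (not isolated), via cyclohexadienone 10 (not isolated)
Conditions: 6 (1.5 equiv, in portions), toluene, 110 °C, sealed tube
Reagents that add atoms: none
Why: Heating opens 6 by four-electron electrocyclic ring opening to (1-ethoxyvinyl)ketene 7, whose ketene C=C adds [2+2] to the electron-rich siloxyalkyne 5 to give vinylcyclobutenone 8; a second four-electron opening gives dienylketene 9, which closes to dienone 10 and enolises to phenol 11. The closest known reaction is the Danheiser benzannulation of cyclobutenones with siloxyalkynes, the established route to resorcinol monosilyl ethers. The one ring formed, flavone ring A, closes by six-electron disrotatory electrocyclisation (C4a''–C8a'') and aromatises by tautomerisation; no stereocentre is created. The step needs regioselectivity in the ketene–alkyne [2+2], and the polarisation of the siloxyalkyne provides it: the aryl-bearing carbon, β to oxygen, is the nucleophilic terminus and bonds to the ketene carbonyl carbon (C8''–C8a''), while the silyloxy carbon bonds to the ketene α-carbon (C7''–C6''). Ring B therefore ends up between the phenol and the silyloxy carbon with the ethoxy group para, and the later tri-ortho-substituted axis is present from the start as an unhindered aryl–alkyne bond.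

Step 5
Reactants: 11 2-[5-(1,3-dioxolan-2-yl)-2-isopropoxyphenyl]-5-ethoxy-3-[(triisopropylsilyl)oxy]phenol
Product: 13 3-(benzyloxy)-2-[5-(1,3-dioxolan-2-yl)-2-isopropoxyphenyl]-5-ethoxyphenol, via benzyl silyl bis-ether 12 (not isolated)
Conditions: BnBr (1.05 equiv), K2CO3, DMF, rt; then TBAF, THF, rt
Reagents that add atoms: benzyl bromide, BrCc1ccccc1
Why: Williamson benzylation of the only free phenol followed by fluoride cleavage of the aryl silyl ether; the two oxygens flanking C8'' are related by the local symmetry of ring A, so the net result is exchange of the base-labile silyl group for a benzyl ether that survives steps 7 and 8, leaving one phenol for the pyranone annulation.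

Step 6
Reactants: 14 3-(4-methoxyphenyl)prop-2-ynoic acid
Product: 15 methyl 3-(4-methoxyphenyl)prop-2-ynoate
Conditions: MeI, K2CO3, DMF, rt
Reagents that add atoms: iodomethane, CI
Why: SN2 alkylation of the carboxylate at room temperature gives the ester without the heating that could decarboxylate an arylpropiolic acid.

Step 7
Reactants: 13 3-(benzyloxy)-2-[5-(1,3-dioxolan-2-yl)-2-isopropoxyphenyl]-5-ethoxyphenol; 15 methyl 3-(4-methoxyphenyl)prop-2-ynoate
Product: 16 methyl (Z)-3-{3-(benzyloxy)-2-[5-(1,3-dioxolan-2-yl)-2-isopropoxyphenyl]-5-ethoxyphenoxy}-3-(4-methoxyphenyl)prop-2-enoate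
Conditions: K2CO3 (0.5 equiv), DMF, 90 °C
Reagents that add atoms: none
Why: Base-catalysed oxa-Michael (Ruhemann-type) addition of the phenoxide to the β-carbon of the arylpropiolate with anti protonation places aryloxy and ester cis; any E isomer converges in step 9 because the push–pull alkene isomerises under acid.

Step 8
Reactants: 16 methyl (Z)-3-{3-(benzyloxy)-2-[5-(1,3-dioxolan-2-yl)-2-isopropoxyphenyl]-5-ethoxyphenoxy}-3-(4-methoxyphenyl)prop-2-enoate
Product: 18 (Z)-3-[3-(benzyloxy)-5-ethoxy-2-(5-formyl-2-isopropoxyphenyl)phenoxy]-3-(4-methoxyphenyl)prop-2-enoic acid, via lithium carboxylate acetal 17 (not isolated)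
Conditions: LiOH, THF/MeOH/H2O, 50 °C; then 1 M HCl, THF, rt
Reagents that add atoms: lithium hydroxide, [Li+].[OH-]; water, O
Why: Saponification as in the classical β-aryloxycinnamic acid route, then brief aqueous acid hydrolysis of the very labile p-alkoxybenzaldehyde acetal, so that no acetal is exposed to the anhydride of step 9 while the conjugated enol ether withstands dilute acid.

Step 9
Reactants: 18 (Z)-3-[3-(benzyloxy)-5-ethoxy-2-(5-formyl-2-isopropoxyphenyl)phenoxy]-3-(4-methoxyphenyl)prop-2-enoic acid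
Product: 20 3-[7-(benzyloxy)-5-ethoxy-2-(4-methoxyphenyl)-4-oxo-4H-chromen-8-yl]-4-isopropoxybenzaldehyde, via mixed trifluoroacetic anhydride 19 (not isolated)
Conditions: (CF3CO)2O, CH2Cl2, 0 °C → rt; aq. NaHCO3
Reagents that add atoms: none
Why: Intramolecular Friedel–Crafts acylation through the mixed anhydride, in which C4a'' is the only free position ortho to the aryloxy oxygen and is activated by the ortho ethoxy and para benzyloxy groups, so the pyranone closes regiospecifically without mineral acid.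

Step 10
Reactants: 20 3-[7-(benzyloxy)-5-ethoxy-2-(4-methoxyphenyl)-4-oxo-4H-chromen-8-yl]-4-isopropoxybenzaldehyde
Product: 21 3-[5,7-dihydroxy-2-(4-methoxyphenyl)-4-oxo-4H-chromen-8-yl]-4-hydroxybenzaldehyde
Conditions: BCl3, C6HMe5, CH2Cl2, −78 °C → rt; aqueous work-up
Reagents that add atoms: none
Why: Lewis acid ether cleavage in which boron chelated between C4''=O and the peri 5''-oxygen directs loss of the ethyl group, while the isopropyl and benzyl ethers are cleaved with pentamethylbenzene as cation trap and the unchelated 4'''-methyl ether is left intact.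

Step 11
Reactants: 21 3-[5,7-dihydroxy-2-(4-methoxyphenyl)-4-oxo-4H-chromen-8-yl]-4-hydroxybenzaldehyde
Product: 22 4-(benzyloxy)-3-[7-(benzyloxy)-5-hydroxy-2-(4-methoxyphenyl)-4-oxo-4H-chromen-8-yl]benzaldehyde
Conditions: BnBr (2.2 equiv), K2CO3, DMF, rt
Reagents that add atoms: benzyl bromide, BrCc1ccccc1
Why: Selective Williamson benzylation of the acidic 7''- and 4'-phenols, the 5''-OH being held in a hydrogen bond to C4''=O and unreactive at room temperature.

Step 12
Reactants: 23 1-(2,4,6-trihydroxyphenyl)ethanone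
Product: 24 1-[2,4-bis(benzyloxy)-6-hydroxyphenyl]ethanone
Conditions: BnBr (2.1 equiv), K2CO3, DMF, rt
Reagents that add atoms: benzyl bromide, BrCc1ccccc1
Why: Williamson bis-benzylation of phloroacetophenone, which stops with one carbonyl-chelated ortho phenol free, as needed for the later ring closure.

Step 13
Reactants: 24 1-[2,4-bis(benzyloxy)-6-hydroxyphenyl]ethanone
Product: 25 tert-butyl 3-[2,4-bis(benzyloxy)-6-hydroxyphenyl]-3-oxopropanoate
Conditions: LiN(SiMe3)2 (3.2 equiv), THF, −78 °C; Boc2O, −78 → 0 °C; aq. NH4Cl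
Reagents that add atoms: di-tert-butyl dicarbonate, CC(C)(C)OC(=O)OC(=O)OC(C)(C)C
Why: Claisen-type C-acylation of the phenoxide–enolate dianion with Boc2O, any aryl carbonate formed passing its acyl group on to carbon, with the third equivalent of base keeping the β-ketoester deprotonated.

Step 14
Reactants: 22 4-(benzyloxy)-3-[7-(benzyloxy)-5-hydroxy-2-(4-methoxyphenyl)-4-oxo-4H-chromen-8-yl]benzaldehyde; 25 tert-butyl 3-[2,4-bis(benzyloxy)-6-hydroxyphenyl]-3-oxopropanoate
Product: 26 tert-butyl 2-[2,4-bis(benzyloxy)-6-hydroxybenzoyl]-3-{4-(benzyloxy)-3-[7-(benzyloxy)-5-hydroxy-2-(4-methoxyphenyl)-4-oxo-4H-chromen-8-yl]phenyl}prop-2-enoate (E/Z mixture)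
Conditions: piperidine (cat.), AcOH (cat.), toluene, 4 Å molecular sieves, rt
Reagents that add atoms: none
Why: Knoevenagel condensation under piperidinium acetate catalysis, in which the carbonyl-chelated ortho phenol should not add to the alkylidene at room temperature.

Step 15
Reactants: 26 tert-butyl 2-[2,4-bis(benzyloxy)-6-hydroxybenzoyl]-3-{4-(benzyloxy)-3-[7-(benzyloxy)-5-hydroxy-2-(4-methoxyphenyl)-4-oxo-4H-chromen-8-yl]phenyl}prop-2-enoate
Product: 28 (2S)-5,7-bis(benzyloxy)-2-{4-(benzyloxy)-3-[7-(benzyloxy)-5-hydroxy-2-(4-methoxyphenyl)-4-oxo-4H-chromen-8-yl]phenyl}-2,3-dihydro-4H-chromen-4-one, via flavanone tert-butyl ester 27 (not isolated)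
Conditions: 9-amino-9-deoxy-epi-quinidine-derived N-[3,5-bis(trifluoromethyl)phenyl]thiourea (10 mol%), toluene, −25 °C; then TsOH·H2O, 80 °C
Reagents that add atoms: none
Why: Enantioselective intramolecular oxa-Michael addition under bifunctional catalysis, the thiourea binding the β-ketoester and the quinuclidine delivering the phenol to one face of the alkylidene to set C2 as S, followed by acid cleavage of the tert-butyl ester and decarboxylation of the β-ketoacid.

Step 16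
Reactants: 28 (2S)-5,7-bis(benzyloxy)-2-{4-(benzyloxy)-3-[7-(benzyloxy)-5-hydroxy-2-(4-methoxyphenyl)-4-oxo-4H-chromen-8-yl]phenyl}-2,3-dihydro-4H-chromen-4-one
Product: 29 (2S)-5,7-dihydroxy-2-{4-hydroxy-3-[5,7-dihydroxy-2-(4-methoxyphenyl)-4-oxo-4H-chromen-8-yl]phenyl}-2,3-dihydro-4H-chromen-4-one (2,3-dihydropodocarpusflavone A)
Conditions: H2 (1 atm), Pd/C, THF/MeOH, rt
Reagents that add atoms: none
Why: Hydrogenolysis of the four benzyl ethers over palladium under neutral conditions, which should spare the flavone C2''=C3'' bond, both carbonyls and the base-sensitive C2 stereocentre.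

**Compound list**

1 | methyl 5-formyl-2-hydroxybenzoate | COC(=O)c1cc(C=O)ccc1O | starting material
2 | methyl 5-formyl-2-isopropoxybenzoate | COC(=O)c1cc(C=O)ccc1OC(C)C | intermediate
3 | methyl 5-(1,3-dioxolan-2-yl)-2-isopropoxybenzoate | COC(=O)c1cc(C2OCCO2)ccc1OC(C)C | intermediate
4 | lithium 2-[5-(1,3-dioxolan-2-yl)-2-isopropoxyphenyl]ethynolate | [Li+].[O-]C#Cc1cc(C2OCCO2)ccc1OC(C)C | intermediate (not isolated)
5 | {[5-(1,3-dioxolan-2-yl)-2-isopropoxyphenyl]ethynyl}oxy(triisopropyl)silane | CC(C)Oc1ccc(C2OCCO2)cc1C#CO[Si](C(C)C)(C(C)C)C(C)C | intermediate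
6 | 3-ethoxycyclobut-2-en-1-one | CCOC1=CC(=O)C1 | starting material
7 | 3-ethoxybuta-1,3-dien-1-one, (1-ethoxyvinyl)ketene | C=C(OCC)C=C=O | intermediate (not isolated)
8 | 2-[5-(1,3-dioxolan-2-yl)-2-isopropoxyphenyl]-4-(1-ethoxyvinyl)-3-[(triisopropylsilyl)oxy]cyclobut-2-en-1-one (racemic) | C=C(OCC)C1C(=O)C(c2cc(C3OCCO3)ccc2OC(C)C)=C1O[Si](C(C)C)(C(C)C)C(C)C | intermediate (not isolated)
9 | (3E)-2-[5-(1,3-dioxolan-2-yl)-2-isopropoxyphenyl]-5-ethoxy-3-[(triisopropylsilyl)oxy]hexa-1,3,5-trien-1-one | O=C=C(c1cc(C2OCCO2)ccc1OC(C)C)/C(O[Si](C(C)C)(C(C)C)C(C)C)=C\C(OCC)=C | intermediate (not isolated)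
10 | 2-[5-(1,3-dioxolan-2-yl)-2-isopropoxyphenyl]-5-ethoxy-3-[(triisopropylsilyl)oxy]cyclohexa-2,4-dien-1-one | O=C1CC(OCC)=CC(O[Si](C(C)C)(C(C)C)C(C)C)=C1c1cc(C2OCCO2)ccc1OC(C)C | intermediate (not isolated)
11 | 2-[5-(1,3-dioxolan-2-yl)-2-isopropoxyphenyl]-5-ethoxy-3-[(triisopropylsilyl)oxy]phenol | CCOc1cc(O)c(-c2cc(C3OCCO3)ccc2OC(C)C)c(O[Si](C(C)C)(C(C)C)C(C)C)c1 | intermediate
12 | {3-(benzyloxy)-2-[5-(1,3-dioxolan-2-yl)-2-isopropoxyphenyl]-5-ethoxyphenoxy}(triisopropyl)silane | CCOc1cc(OCc2ccccc2)c(-c2cc(C3OCCO3)ccc2OC(C)C)c(O[Si](C(C)C)(C(C)C)C(C)C)c1 | intermediate (not isolated)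
13 | 3-(benzyloxy)-2-[5-(1,3-dioxolan-2-yl)-2-isopropoxyphenyl]-5-ethoxyphenol | CCOc1cc(O)c(-c2cc(C3OCCO3)ccc2OC(C)C)c(OCc2ccccc2)c1 | intermediate
14 | 3-(4-methoxyphenyl)prop-2-ynoic acid | COc1ccc(C#CC(=O)O)cc1 | starting material
15 | methyl 3-(4-methoxyphenyl)prop-2-ynoate | COc1ccc(C#CC(=O)OC)cc1 | intermediate
16 | methyl (Z)-3-{3-(benzyloxy)-2-[5-(1,3-dioxolan-2-yl)-2-isopropoxyphenyl]-5-ethoxyphenoxy}-3-(4-methoxyphenyl)prop-2-enoate | COC(=O)/C=C(\Oc1cc(OCC)cc(OCc2ccccc2)c1-c1cc(C2OCCO2)ccc1OC(C)C)c1ccc(OC)cc1 | intermediate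
17 | lithium (Z)-3-{3-(benzyloxy)-2-[5-(1,3-dioxolan-2-yl)-2-isopropoxyphenyl]-5-ethoxyphenoxy}-3-(4-methoxyphenyl)prop-2-enoate | [Li+].[O-]C(=O)/C=C(\Oc1cc(OCC)cc(OCc2ccccc2)c1-c1cc(C2OCCO2)ccc1OC(C)C)c1ccc(OC)cc1 | intermediate (not isolated)
18 | (Z)-3-[3-(benzyloxy)-5-ethoxy-2-(5-formyl-2-isopropoxyphenyl)phenoxy]-3-(4-methoxyphenyl)prop-2-enoic acid | OC(=O)/C=C(\Oc1cc(OCC)cc(OCc2ccccc2)c1-c1cc(C=O)ccc1OC(C)C)c1ccc(OC)cc1 | intermediate
19 | (Z)-3-[3-(benzyloxy)-5-ethoxy-2-(5-formyl-2-isopropoxyphenyl)phenoxy]-3-(4-methoxyphenyl)prop-2-enoic trifluoroacetic anhydride | O=C(OC(=O)C(F)(F)F)/C=C(\Oc1cc(OCC)cc(OCc2ccccc2)c1-c1cc(C=O)ccc1OC(C)C)c1ccc(OC)cc1 | intermediate (not isolated)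
20 | 3-[7-(benzyloxy)-5-ethoxy-2-(4-methoxyphenyl)-4-oxo-4H-chromen-8-yl]-4-isopropoxybenzaldehyde | COc1ccc(-c2cc(=O)c3c(OCC)cc(OCc4ccccc4)c(-c4cc(C=O)ccc4OC(C)C)c3o2)cc1 | intermediate
21 | 3-[5,7-dihydroxy-2-(4-methoxyphenyl)-4-oxo-4H-chromen-8-yl]-4-hydroxybenzaldehyde | COc1ccc(-c2cc(=O)c3c(O)cc(O)c(-c4cc(C=O)ccc4O)c3o2)cc1 | intermediate
22 | 4-(benzyloxy)-3-[7-(benzyloxy)-5-hydroxy-2-(4-methoxyphenyl)-4-oxo-4H-chromen-8-yl]benzaldehyde | COc1ccc(-c2cc(=O)c3c(O)cc(OCc4ccccc4)c(-c4cc(C=O)ccc4OCc4ccccc4)c3o2)cc1 | intermediate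
23 | 1-(2,4,6-trihydroxyphenyl)ethanone | CC(=O)c1c(O)cc(O)cc1O | starting material
24 | 1-[2,4-bis(benzyloxy)-6-hydroxyphenyl]ethanone | CC(=O)c1c(O)cc(OCc2ccccc2)cc1OCc1ccccc1 | intermediate
25 | tert-butyl 3-[2,4-bis(benzyloxy)-6-hydroxyphenyl]-3-oxopropanoate | CC(C)(C)OC(=O)CC(=O)c1c(O)cc(OCc2ccccc2)cc1OCc1ccccc1 | intermediate
26 | tert-butyl 2-[2,4-bis(benzyloxy)-6-hydroxybenzoyl]-3-{4-(benzyloxy)-3-[7-(benzyloxy)-5-hydroxy-2-(4-methoxyphenyl)-4-oxo-4H-chromen-8-yl]phenyl}prop-2-enoate (E/Z mixture) | CC(C)(C)OC(=O)C(=Cc1ccc(OCc2ccccc2)c(-c2c(OCc3ccccc3)cc(O)c3c(=O)cc(-c4ccc(OC)cc4)oc23)c1)C(=O)c1c(O)cc(OCc2ccccc2)cc1OCc1ccccc1 | intermediate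
27 | tert-butyl (2S)-5,7-bis(benzyloxy)-2-{4-(benzyloxy)-3-[7-(benzyloxy)-5-hydroxy-2-(4-methoxyphenyl)-4-oxo-4H-chromen-8-yl]phenyl}-4-oxochromane-3-carboxylate (C3 epimerisable) | COc1ccc(-c2cc(=O)c3c(O)cc(OCc4ccccc4)c(-c4cc([C@@H]5C(C(=O)OC(C)(C)C)C(=O)c6c(OCc7ccccc7)cc(OCc7ccccc7)cc6O5)ccc4OCc4ccccc4)c3o2)cc1 | intermediate (not isolated)
28 | (2S)-5,7-bis(benzyloxy)-2-{4-(benzyloxy)-3-[7-(benzyloxy)-5-hydroxy-2-(4-methoxyphenyl)-4-oxo-4H-chromen-8-yl]phenyl}-2,3-dihydro-4H-chromen-4-one | COc1ccc(-c2cc(=O)c3c(O)cc(OCc4ccccc4)c(-c4cc([C@@H]5CC(=O)c6c(OCc7ccccc7)cc(OCc7ccccc7)cc6O5)ccc4OCc4ccccc4)c3o2)cc1 | intermediate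
29 | (2S)-5,7-dihydroxy-2-{4-hydroxy-3-[5,7-dihydroxy-2-(4-methoxyphenyl)-4-oxo-4H-chromen-8-yl]phenyl}-2,3-dihydro-4H-chromen-4-one, 2,3-dihydropodocarpusflavone A | COc1ccc(-c2cc(=O)c3c(O)cc(O)c(-c4cc([C@@H]5CC(=O)c6c(O)cc(O)cc6O5)ccc4O)c3o2)cc1 | target

**Count and risks**

Total steps: 16. Longest linear sequence: 13 steps (1–5, 7–11, 14–16).

Step 4. The vinylogous-ester cyclobutenone may open too slowly, so that thermal rearrangement of the siloxyalkyne to a silylketene, self-condensation of the vinylketene and O-acylation of the product phenol by the vinylketene outrun the [2+2] step. The fallback makes the C3'–C8'' bond by Suzuki–Miyaura coupling. It sets out from 24. Claisen–Schmidt condensation with 4-methoxybenzaldehyde (KOH, EtOH) should give (E)-1-[2,4-bis(benzyloxy)-6-hydroxyphenyl]-3-(4-methoxyphenyl)prop-2-en-1-one F1. Oxidative cyclisation (I2 cat., DMSO, 130 °C) should give 5,7-bis(benzyloxy)-2-(4-methoxyphenyl)-4H-chromen-4-one F2. Electrophilic iodination at the less hindered C8 (benzyltrimethylammonium dichloroiodate, CaCO3, CH2Cl2/MeOH) should give 5,7-bis(benzyloxy)-8-iodo-2-(4-methoxyphenyl)-4H-chromen-4-one F3. Coupling with commercial [2-(benzyloxy)-5-formylphenyl]boronic acid (Pd(PPh3)4, K2CO3, DMF/H2O, 90 °C) should give 4-(benzyloxy)-3-[5,7-bis(benzyloxy)-2-(4-methoxyphenyl)-4-oxo-4H-chromen-8-yl]benzaldehyde F4. Chelation-controlled removal of the peri benzyl group (MgBr2·OEt2, toluene/Et2O, reflux) comes back to the route at 22.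

Step 15. Enantiomeric purity may be lost through uncatalysed or amine-residue-catalysed background ring closure, and through reversible opening of the para-oxygenated benzylic ether during the acid decarboxylation. The fallback replaces asymmetric catalysis by resolution. It sets out from 26. Ring closure with an achiral base (Et3N, toluene, rt) should give racemic tert-butyl 5,7-bis(benzyloxy)-2-{4-(benzyloxy)-3-[7-(benzyloxy)-5-hydroxy-2-(4-methoxyphenyl)-4-oxo-4H-chromen-8-yl]phenyl}-4-oxochromane-3-carboxylate F9. Decarboxylation (TsOH, toluene, 80 °C) should give racemic 5,7-bis(benzyloxy)-2-{4-(benzyloxy)-3-[7-(benzyloxy)-5-hydroxy-2-(4-methoxyphenyl)-4-oxo-4H-chromen-8-yl]phenyl}-2,3-dihydro-4H-chromen-4-one F10. Kinetic resolution by asymmetric transfer hydrogenation (Cp*RhCl(TsDPEN) in the enantiomeric form that reduces the (2R) ketone faster, HCO2H/Et3N, EtOAc, rt) should convert the unwanted enantiomer into (2R,4R)-5,7-bis(benzyloxy)-2-{4-(benzyloxy)-3-[7-(benzyloxy)-5-hydroxy-2-(4-methoxyphenyl)-4-oxo-4H-chromen-8-yl]phenyl}chroman-4-ol F11. The unreduced ketone is 28, where the route is rejoined.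

Step 9. The mixed anhydride of a vinylogous carbonic acid may be too weak an electrophile, and the aryl vinyl ether may be cleaved by acid before the ring closes. The fallback builds the pyranone from an ortho-hydroxyaryl ynone instead. It sets out from 13. Ortho-formylation at the only free ortho position (MgCl2, Et3N, paraformaldehyde, MeCN, reflux; Casnati–Skattebøl) should give 4-(benzyloxy)-3-[5-(1,3-dioxolan-2-yl)-2-isopropoxyphenyl]-6-ethoxy-2-hydroxybenzaldehyde F5. Addition of lithium (4-methoxyphenyl)acetylide (2.2 equiv, THF, −78 °C) should give 1-{4-(benzyloxy)-3-[5-(1,3-dioxolan-2-yl)-2-isopropoxyphenyl]-6-ethoxy-2-hydroxyphenyl}-3-(4-methoxyphenyl)prop-2-yn-1-ol F6. Oxidation (MnO2, CH2Cl2) should give 1-{4-(benzyloxy)-3-[5-(1,3-dioxolan-2-yl)-2-isopropoxyphenyl]-6-ethoxy-2-hydroxyphenyl}-3-(4-methoxyphenyl)prop-2-yn-1-one F7. Six-endo cyclisation through the enaminone (Et2NH, EtOH, reflux) should give 7-(benzyloxy)-8-[5-(1,3-dioxolan-2-yl)-2-isopropoxyphenyl]-5-ethoxy-2-(4-methoxyphenyl)-4H-chromen-4-one F8. Aqueous HCl in THF then releases the aldehyde and comes back to the route at 20.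

**Further compounds**

F1 | step 4 | (E)-1-[2,4-bis(benzyloxy)-6-hydroxyphenyl]-3-(4-methoxyphenyl)prop-2-en-1-one | COc1ccc(/C=C/C(=O)c2c(O)cc(OCc3ccccc3)cc2OCc2ccccc2)cc1
F2 | step 4 | 5,7-bis(benzyloxy)-2-(4-methoxyphenyl)-4H-chromen-4-one | COc1ccc(-c2cc(=O)c3c(OCc4ccccc4)cc(OCc4ccccc4)cc3o2)cc1
F3 | step 4 | 5,7-bis(benzyloxy)-8-iodo-2-(4-methoxyphenyl)-4H-chromen-4-one | COc1ccc(-c2cc(=O)c3c(OCc4ccccc4)cc(OCc4ccccc4)c(I)c3o2)cc1
F4 | step 4 | 4-(benzyloxy)-3-[5,7-bis(benzyloxy)-2-(4-methoxyphenyl)-4-oxo-4H-chromen-8-yl]benzaldehyde | COc1ccc(-c2cc(=O)c3c(OCc4ccccc4)cc(OCc4ccccc4)c(-c4cc(C=O)ccc4OCc4ccccc4)c3o2)cc1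
F5 | step 9 | 4-(benzyloxy)-3-[5-(1,3-dioxolan-2-yl)-2-isopropoxyphenyl]-6-ethoxy-2-hydroxybenzaldehyde | O=Cc1c(O)c(-c2cc(C3OCCO3)ccc2OC(C)C)c(OCc2ccccc2)cc1OCC
F6 | step 9 | 1-{4-(benzyloxy)-3-[5-(1,3-dioxolan-2-yl)-2-isopropoxyphenyl]-6-ethoxy-2-hydroxyphenyl}-3-(4-methoxyphenyl)prop-2-yn-1-ol (racemic) | COc1ccc(C#CC(O)c2c(O)c(-c3cc(C4OCCO4)ccc3OC(C)C)c(OCc3ccccc3)cc2OCC)cc1
F7 | step 9 | 1-{4-(benzyloxy)-3-[5-(1,3-dioxolan-2-yl)-2-isopropoxyphenyl]-6-ethoxy-2-hydroxyphenyl}-3-(4-methoxyphenyl)prop-2-yn-1-one | COc1ccc(C#CC(=O)c2c(O)c(-c3cc(C4OCCO4)ccc3OC(C)C)c(OCc3ccccc3)cc2OCC)cc1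
F8 | step 9 | 7-(benzyloxy)-8-[5-(1,3-dioxolan-2-yl)-2-isopropoxyphenyl]-5-ethoxy-2-(4-methoxyphenyl)-4H-chromen-4-one | COc1ccc(-c2cc(=O)c3c(OCC)cc(OCc4ccccc4)c(-c4cc(C5OCCO5)ccc4OC(C)C)c3o2)cc1
F9 | step 15 | racemic tert-butyl 5,7-bis(benzyloxy)-2-{4-(benzyloxy)-3-[7-(benzyloxy)-5-hydroxy-2-(4-methoxyphenyl)-4-oxo-4H-chromen-8-yl]phenyl}-4-oxochromane-3-carboxylate | COc1ccc(-c2cc(=O)c3c(O)cc(OCc4ccccc4)c(-c4cc(C5C(C(=O)OC(C)(C)C)C(=O)c6c(OCc7ccccc7)cc(OCc7ccccc7)cc6O5)ccc4OCc4ccccc4)c3o2)cc1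
F10 | step 15 | racemic 5,7-bis(benzyloxy)-2-{4-(benzyloxy)-3-[7-(benzyloxy)-5-hydroxy-2-(4-methoxyphenyl)-4-oxo-4H-chromen-8-yl]phenyl}-2,3-dihydro-4H-chromen-4-one | COc1ccc(-c2cc(=O)c3c(O)cc(OCc4ccccc4)c(-c4cc(C5CC(=O)c6c(OCc7ccccc7)cc(OCc7ccccc7)cc6O5)ccc4OCc4ccccc4)c3o2)cc1
F11 | step 15 | (2R,4R)-5,7-bis(benzyloxy)-2-{4-(benzyloxy)-3-[7-(benzyloxy)-5-hydroxy-2-(4-methoxyphenyl)-4-oxo-4H-chromen-8-yl]phenyl}chroman-4-ol | COc1ccc(-c2cc(=O)c3c(O)cc(OCc4ccccc4)c(-c4cc([C@H]5C[C@@H](O)c6c(OCc7ccccc7)cc(OCc7ccccc7)cc6O5)ccc4OCc4ccccc4)c3o2)cc1
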